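Ring A of the drimane is cut at C2–C3, the only ring-A bond that joins two plain methylene carbons and that lies between the quaternary carbons C4 and C10. Ring-closing olefin metathesis of a fully substituted ring-B cyclohexanone, whose C10 allyl and C5 1,1-dimethylallyl groups are trans, closes ring A and fixes the trans-decalin in one operation; hydrogenation then saturates C2–C3. The precursor is built on ring B alone: organocatalytic annulation sets C5, two conjugate additions build C10, and enolate benzylation brings in C11 and the arene. The arene later becomes the epoxyquinone and is esterified with a hydroxymethylglutarate from (R)-mevalonolactone.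

Key step: step 12

Remark: locants C1–C12 are drimane locants (C11 = benzylic CH2, C12 = exocyclic methylene carbon); primed locants C1'–C6' denote the six-membered ring that becomes the epoxyquinone, C1' being bonded to C11.
Remark: compounds 1, 3, 9 and 24 are taken as commercially available.

Step 1
Reactants: 1 methyl 3,3-dimethylpent-4-enoate
Product: 2 3,3-dimethylpent-4-enal
Conditions: i-Bu2AlH (1.05 equiv), CH2Cl2, −78 °C; aqueous potassium sodium tartrate
Reagents that add atoms: none
Why: Partial hydride reduction of an ester with i-Bu2AlH at −78 °C should stop at the aldehyde because the tetrahedral aluminium hemiacetal survives until work-up.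

Step 2
Reactants: 2 3,3-dimethylpent-4-enal, 3 but-3-en-2-one
Product: 4 (2S)-2-(2-methylbut-3-en-2-yl)-5-oxohexanal
Conditions: (S)-2-[diphenyl(trimethylsilyloxy)methyl]pyrrolidine (10 mol %), ethyl 3,4-dihydroxybenzoate (20 mol %), neat, 4 °C
Reagents that add atoms: none
Why: Enamine-catalysed asymmetric Michael addition of an aldehyde to a vinyl ketone; the diphenyl(silyloxy)methyl group of the (S)-catalyst shields one face of the E-enamine, so the enone is attacked from the other face and C5 is set as S in 4.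

Step 3
Reactants: 4 (2S)-2-(2-methylbut-3-en-2-yl)-5-oxohexanal
Product: 5 (4R)-4-(2-methylbut-3-en-2-yl)cyclohex-2-en-1-one
Conditions: KOH (0.1 M aq), n-Bu4NOH (cat.), Et2O/THF, 40 °C
Reagents that add atoms: none
Why: Intramolecular aldol condensation of the methyl ketone onto the aldehyde (Robinson-type cyclodehydration) should give the cyclohexenone; C5, shielded by the tert-alkyl group, is expected to keep its configuration (the descriptor changes only by priority).

Step 4
Reactants: 5 (4R)-4-(2-methylbut-3-en-2-yl)cyclohex-2-en-1-one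
Product: 7 (4R)-3-methyl-4-(2-methylbut-3-en-2-yl)cyclohex-2-en-1-one, via lithium enolate 6 (not isolated)
Conditions: MeLi, CuI, Et2O, −78 to −40 °C; then N-tert-butylbenzenesulfinimidoyl chloride, THF, −78 °C
Reagents that add atoms: methyllithium, [Li]C
Why: Conjugate addition of the Gilman cuprate gives the regiodefined enolate 6, and Mukaiyama dehydrogenation (α-sulfenylation by the sulfinimidoyl chloride, then syn-elimination) should restore the C9=C10 enone in the same flask, so the transient C10 centre is erased and C5 is untouched.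

Step 5
Reactants: 7 (4R)-3-methyl-4-(2-methylbut-3-en-2-yl)cyclohex-2-en-1-one
Product: 8 trimethyl{[(3S,4S)-3-methyl-4-(2-methylbut-3-en-2-yl)-3-(prop-2-en-1-yl)cyclohex-1-en-1-yl]oxy}silane
Conditions: allylMgBr, CuBr·SMe2 (1.1 equiv), TMSCl, THF, −78 °C; Et3N, pentane, cold aqueous NaHCO3
Reagents that add atoms: allylmagnesium bromide, C=CC[Mg]Br; chlorotrimethylsilane, C[Si](C)(C)Cl
Why: Copper-mediated conjugate allylation accelerated by TMSCl traps the enolate regiospecifically as the C8–C9 silyl enol ether; the quaternary centre C10 is set by attack anti to the bulky C5 substituent, which places allyl trans and methyl cis to it.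

Step 6
Reactants: 9 4-bromo-2,5-dimethoxybenzaldehyde
Product: 10 4-bromo-2-hydroxy-5-methoxybenzaldehyde
Conditions: BCl3 (1.1 equiv), CH2Cl2, −78 to 0 °C; H2O
Reagents that add atoms: none
Why: Chelation-controlled Lewis-acid demethylation: BCl3 bound to the aldehyde oxygen should cleave only the methyl ether ortho to the formyl group.

Step 7
Reactants: 10 4-bromo-2-hydroxy-5-methoxybenzaldehyde
Product: 11 5-bromo-2-formyl-4-methoxyphenyl diethylcarbamate
Conditions: Et2NCOCl, K2CO3, MeCN, 80 °C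
Reagents that add atoms: N,N-diethylcarbamoyl chloride, CCN(CC)C(=O)Cl
Why: O-Carbamoylation of the phenoxide gives an aryl carbamate that should survive the later basic, reductive and Lewis-acidic steps and is cleaved by hydride in step 15.

Step 8
Reactants: 11 5-bromo-2-formyl-4-methoxyphenyl diethylcarbamate
Product: 12 methyl 5-[(diethylcarbamoyl)oxy]-4-formyl-2-methoxybenzoate
Conditions: CO (1 atm), MeOH, Pd(OAc)2 (5 mol %), dppf (10 mol %), Et3N, DMF, 70 °C
Reagents that add atoms: carbon monoxide, [C-]#[O+]; methanol, CO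
Why: Palladium-catalysed alkoxycarbonylation of the aryl bromide (oxidative addition to zerovalent palladium, CO insertion, methanolysis) installs the future hydroxymethyl carbon as a robust methyl ester while aldehyde and carbamate stay inert.

Step 9
Reactants: 12 methyl 5-[(diethylcarbamoyl)oxy]-4-formyl-2-methoxybenzoate
Product: 13 methyl 5-[(diethylcarbamoyl)oxy]-4-(hydroxymethyl)-2-methoxybenzoate
Conditions: NaBH4, MeOH/THF, 0 °C
Reagents that add atoms: none
Why: Chemoselective borohydride reduction of the aldehyde; ester and carbamate are not reduced at 0 °C.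

Step 10
Reactants: 13 methyl 5-[(diethylcarbamoyl)oxy]-4-(hydroxymethyl)-2-methoxybenzoate
Product: 14 methyl 4-(bromomethyl)-5-[(diethylcarbamoyl)oxy]-2-methoxybenzoate
Conditions: CBr4, PPh3, CH2Cl2, 0 °C
Reagents that add atoms: tetrabromomethane, BrC(Br)(Br)Br
Why: Appel bromination of the primary benzylic alcohol under neutral conditions.

Step 11
Reactants: 8 trimethyl{[(3S,4S)-3-methyl-4-(2-methylbut-3-en-2-yl)-3-(prop-2-en-1-yl)cyclohex-1-en-1-yl]oxy}silane, 14 methyl 4-(bromomethyl)-5-[(diethylcarbamoyl)oxy]-2-methoxybenzoate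
Product: 17 methyl 5-[(diethylcarbamoyl)oxy]-2-methoxy-4-{[(1R,2S,3S)-2-methyl-3-(2-methylbut-3-en-2-yl)-6-oxo-2-(prop-2-en-1-yl)cyclohexyl]methyl}benzoate, via lithium enolate 15 (not isolated), via C9-epimeric ketone 16 (not isolated)
Conditions: MeLi (1.0 equiv), THF, 0 °C; 14, DMPU, −78 to 0 °C; then NaOMe (0.2 equiv), MeOH, rt
Reagents that add atoms: none
Why: Regiospecific lithium enolate generation from the silyl enol ether followed by SN2 C-alkylation with the benzylic bromide; attack is expected anti to the axial C10 methyl group (16), and base equilibration through the enolate should move C11 into the equatorial position, cis to the C10 methyl group and trans to the allyl group (17).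

Step 12
Reactants: 17 methyl 5-[(diethylcarbamoyl)oxy]-2-methoxy-4-{[(1R,2S,3S)-2-methyl-3-(2-methylbut-3-en-2-yl)-6-oxo-2-(prop-2-en-1-yl)cyclohexyl]methyl}benzoate
Product: 18 methyl 5-[(diethylcarbamoyl)oxy]-2-methoxy-4-{[(1R,4aS,8aS)-5,5,8a-trimethyl-2-oxo-1,2,3,4,4a,5,8,8a-octahydronaphthalen-1-yl]methyl}benzoate
Conditions: second-generation Grubbs catalyst, (H2IMes)(PCy3)Cl2Ru=CHPh (5 mol %), degassed CH2Cl2 (5 mM), 40 °C
Reagents that add atoms: none
Why: Ring-closing olefin metathesis by the Chauvin mechanism: the ruthenium alkylidene loads on the unhindered allyl terminus and a [2+2]/retro-[2+2] sequence with the neopentyl vinyl group forms C2=C3 with loss of ethene. The closest known reaction type is diene ring-closing metathesis to cyclohexenes next to a gem-dimethyl carbon. Ring A closes as a six-membered cycloalkene by joining the C10 allyl arm to the C5 1,1-dimethylallyl arm, and because these arms are trans on ring B the decalin is necessarily trans-fused. No new stereocentre is created and C5, C9 and C10 are untouched. The step needs ring closure to win over intermolecular metathesis and over alkene migration. High dilution, the Thorpe–Ingold effect of C4 and the diequatorial arrangement of the two arms should secure the first, and the hydride-free, degassed medium the second.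

Step 13
Reactants: 18 methyl 5-[(diethylcarbamoyl)oxy]-2-methoxy-4-{[(1R,4aS,8aS)-5,5,8a-trimethyl-2-oxo-1,2,3,4,4a,5,8,8a-octahydronaphthalen-1-yl]methyl}benzoate
Product: 19 methyl 5-[(diethylcarbamoyl)oxy]-2-methoxy-4-{[(1R,4aS,8aS)-5,5,8a-trimethyl-2-oxodecahydronaphthalen-1-yl]methyl}benzoate
Conditions: H2 (1 atm), 10% Pd/C, EtOAc, rt
Reagents that add atoms: none
Why: Heterogeneous catalytic hydrogenation of the cis-disubstituted C2=C3 alkene; ketone, ester, carbamate and all stereocentres are unaffected.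

Step 14
Reactants: 19 methyl 5-[(diethylcarbamoyl)oxy]-2-methoxy-4-{[(1R,4aS,8aS)-5,5,8a-trimethyl-2-oxodecahydronaphthalen-1-yl]methyl}benzoate
Product: 20 methyl 5-[(diethylcarbamoyl)oxy]-2-methoxy-4-{[(1S,4aS,8aS)-5,5,8a-trimethyl-2-methylidenedecahydronaphthalen-1-yl]methyl}benzoate
Conditions: Zn, CH2Br2, TiCl4 (Lombardo reagent, preformed in THF), CH2Cl2, 0 °C to rt
Reagents that add atoms: dibromomethane, BrCBr
Why: Lombardo methylenation with the gem-dimetallic CH2 reagent converts the hindered, enolisable C8 ketone into the exocyclic methylene under non-basic conditions, so C9 should not epimerise (its descriptor changes only by priority) and ester and carbamate are untouched.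

Step 15
Reactants: 20 methyl 5-[(diethylcarbamoyl)oxy]-2-methoxy-4-{[(1S,4aS,8aS)-5,5,8a-trimethyl-2-methylidenedecahydronaphthalen-1-yl]methyl}benzoate
Product: 21 5-(hydroxymethyl)-4-methoxy-2-{[(1S,4aS,8aS)-5,5,8a-trimethyl-2-methylidenedecahydronaphthalen-1-yl]methyl}phenol
Conditions: LiAlH4 (excess), THF, 0 °C to reflux; aqueous potassium sodium tartrate
Reagents that add atoms: none
Why: Hydride reduction of the methyl ester to the benzylic alcohol and, in the same operation, reductive cleavage of the aryl carbamate to the phenol; the isolated exocyclic alkene is inert to LiAlH4.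

Step 16
Reactants: 21 5-(hydroxymethyl)-4-methoxy-2-{[(1S,4aS,8aS)-5,5,8a-trimethyl-2-methylidenedecahydronaphthalen-1-yl]methyl}phenol
Product: 22 5-(hydroxymethyl)-4,4-dimethoxy-2-{[(1S,4aS,8aS)-5,5,8a-trimethyl-2-methylidenedecahydronaphthalen-1-yl]methyl}cyclohexa-2,5-dien-1-one
Conditions: PhI(OAc)2, NaHCO3, MeOH, 0 °C
Reagents that add atoms: methanol, CO
Why: Oxidative dearomatisation of a para-methoxyphenol with a hypervalent iodine reagent; methanol adds para to the phenol oxygen, so the ketone arises at C2' next to the terpenoid-bearing C1' and the dimethyl ketal at C5' next to the hydroxymethyl-bearing C4'.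

Step 17
Reactants: 22 5-(hydroxymethyl)-4,4-dimethoxy-2-{[(1S,4aS,8aS)-5,5,8a-trimethyl-2-methylidenedecahydronaphthalen-1-yl]methyl}cyclohexa-2,5-dien-1-one
Product: 23 (1R,6S)-4-(hydroxymethyl)-5,5-dimethoxy-1-{[(1S,4aS,8aS)-5,5,8a-trimethyl-2-methylidenedecahydronaphthalen-1-yl]methyl}-7-oxabicyclo[4.1.0]hept-3-en-2-one
Conditions: t-BuOOH, N-benzylcinchoninium or N-benzylcinchonidinium chloride (10 mol %, the pseudoenantiomer that gives 23), NaOH (aq, 0.2 equiv), toluene, 0 °C to rt
Reagents that add atoms: tert-butyl hydroperoxide, CC(C)(C)OO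
Why: Weitz–Scheffer nucleophilic epoxidation under chiral phase-transfer catalysis: the peroxide anion adds to the unsubstituted β-carbon C6' and not to the fully substituted β-carbon C4', and enolate ring closure gives the cis epoxide across C1'–C6'; the face is to be imposed by the chiral ammonium ion pair.

Step 18
Reactants: 24 (4R)-4-hydroxy-4-methyloxan-2-one [(R)-mevalonolactone]
Product: 26 prop-2-en-1-yl (3R)-3,5-dihydroxy-3-methylpentanoate, via potassium mevalonate 25 (not isolated)
Conditions: KOH (1.0 equiv), H2O/MeOH, rt, evaporate; allyl bromide, DMF, rt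
Reagents that add atoms: potassium hydroxide, [K+].[OH-]; allyl bromide, C=CCBr
Why: Saponification of the lactone and SN2 O-alkylation of the carboxylate give the open-chain allyl ester; the quaternary carbinol centre is not involved and stays R.

Step 19
Reactants: 26 prop-2-en-1-yl (3R)-3,5-dihydroxy-3-methylpentanoate
Product: 27 (3R)-3-hydroxy-3-methyl-5-oxo-5-(prop-2-en-1-yloxy)pentanoic acid
Conditions: TEMPO (20 mol %), PhI(OAc)2 (2.2 equiv), MeCN/H2O 1:1, rt
Reagents that add atoms: water, O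
Why: Oxoammonium (TEMPO) oxidation with PhI(OAc)2 as terminal oxidant takes only the primary alcohol through the aldehyde hydrate to the carboxylic acid; the tertiary alcohol cannot be oxidised.

Step 20
Reactants: 23 (1R,6S)-4-(hydroxymethyl)-5,5-dimethoxy-1-{[(1S,4aS,8aS)-5,5,8a-trimethyl-2-methylidenedecahydronaphthalen-1-yl]methyl}-7-oxabicyclo[4.1.0]hept-3-en-2-one, 27 (3R)-3-hydroxy-3-methyl-5-oxo-5-(prop-2-en-1-yloxy)pentanoic acid
Product: 28 1-(prop-2-en-1-yl) 5-({(1R,6S)-5,5-dimethoxy-2-oxo-1-{[(1S,4aS,8aS)-5,5,8a-trimethyl-2-methylidenedecahydronaphthalen-1-yl]methyl}-7-oxabicyclo[4.1.0]hept-3-en-4-yl}methyl) (3S)-3-hydroxy-3-methylpentanedioate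
Conditions: EDC·HCl, DMAP (0.2 equiv), CH2Cl2, 0 °C to rt
Reagents that add atoms: none
Why: Steglich-type carbodiimide esterification of the primary allylic alcohol; the tertiary hydroxyl group does not compete, and the glutarate centre is unchanged in space (its descriptor becomes S only by priority).

Step 21
Reactants: 28 1-(prop-2-en-1-yl) 5-({(1R,6S)-5,5-dimethoxy-2-oxo-1-{[(1S,4aS,8aS)-5,5,8a-trimethyl-2-methylidenedecahydronaphthalen-1-yl]methyl}-7-oxabicyclo[4.1.0]hept-3-en-4-yl}methyl) (3S)-3-hydroxy-3-methylpentanedioate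
Product: 29 (3S)-5-({(1R,6S)-5,5-dimethoxy-2-oxo-1-{[(1S,4aS,8aS)-5,5,8a-trimethyl-2-methylidenedecahydronaphthalen-1-yl]methyl}-7-oxabicyclo[4.1.0]hept-3-en-4-yl}methoxy)-3-hydroxy-3-methyl-5-oxopentanoic acid
Conditions: Pd(PPh3)4 (5 mol %), N-methylaniline (3 equiv), THF, 0 °C
Reagents that add atoms: none
Why: Deallylation catalysed by zerovalent palladium (Tsuji–Trost ionisation, allyl transfer to the amine); the unhindered allyl ester should ionise far faster than the hindered, electron-poor allylic ester of the core, and the weakly nucleophilic scavenger should not add to the enone or the epoxide.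

Step 22
Reactants: 29 (3S)-5-({(1R,6S)-5,5-dimethoxy-2-oxo-1-{[(1S,4aS,8aS)-5,5,8a-trimethyl-2-methylidenedecahydronaphthalen-1-yl]methyl}-7-oxabicyclo[4.1.0]hept-3-en-4-yl}methoxy)-3-hydroxy-3-methyl-5-oxopentanoic acid
Product: 30 4'-oxomacrophorin D, (3S)-5-({(1R,6S)-2,5-dioxo-1-{[(1S,4aS,8aS)-5,5,8a-trimethyl-2-methylidenedecahydronaphthalen-1-yl]methyl}-7-oxabicyclo[4.1.0]hept-3-en-4-yl}methoxy)-3-hydroxy-3-methyl-5-oxopentanoic acid
Conditions: montmorillonite K10, wet CH2Cl2, rt; elution with EtOAc/MeOH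
Reagents that add atoms: water, O
Why: Mild acid-catalysed hydrolysis of the dimethyl ketal on acidic clay should unveil the second carbonyl group of the epoxyquinone without isomerising the exocyclic alkene, opening the epoxide or dehydrating the tertiary alcohol.

Compound list
1 | methyl 3,3-dimethylpent-4-enoate | COC(=O)CC(C)(C)C=C | starting material
2 | 3,3-dimethylpent-4-enal | O=CCC(C)(C)C=C | intermediate
3 | but-3-en-2-one | CC(=O)C=C | starting material
4 | (2S)-2-(2-methylbut-3-en-2-yl)-5-oxohexanal | CC(=O)CC[C@H](C=O)C(C)(C)C=C | intermediate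
5 | (4R)-4-(2-methylbut-3-en-2-yl)cyclohex-2-en-1-one | O=C1C=C[C@H](C(C)(C)C=C)CC1 | intermediate
6 | lithium (3S,4R)-3-methyl-4-(2-methylbut-3-en-2-yl)cyclohex-1-en-1-olate | [Li]OC1=C[C@@H](C)[C@H](C(C)(C)C=C)CC1 | intermediate
7 | (4R)-3-methyl-4-(2-methylbut-3-en-2-yl)cyclohex-2-en-1-one | O=C1C=C(C)[C@H](C(C)(C)C=C)CC1 | intermediate
8 | trimethyl{[(3S,4S)-3-methyl-4-(2-methylbut-3-en-2-yl)-3-(prop-2-en-1-yl)cyclohex-1-en-1-yl]oxy}silane | C[Si](C)(C)OC1=C[C@@](C)(CC=C)[C@H](C(C)(C)C=C)CC1 | intermediate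
9 | 4-bromo-2,5-dimethoxybenzaldehyde | COc1cc(C=O)c(OC)cc1Br | starting material
10 | 4-bromo-2-hydroxy-5-methoxybenzaldehyde | COc1cc(C=O)c(O)cc1Br | intermediate
11 | 5-bromo-2-formyl-4-methoxyphenyl diethylcarbamate | CCN(CC)C(=O)Oc1cc(Br)c(OC)cc1C=O | intermediate
12 | methyl 5-[(diethylcarbamoyl)oxy]-4-formyl-2-methoxybenzoate | CCN(CC)C(=O)Oc1cc(C(=O)OC)c(OC)cc1C=O | intermediate
13 | methyl 5-[(diethylcarbamoyl)oxy]-4-(hydroxymethyl)-2-methoxybenzoate | CCN(CC)C(=O)Oc1cc(C(=O)OC)c(OC)cc1CO | intermediate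
14 | methyl 4-(bromomethyl)-5-[(diethylcarbamoyl)oxy]-2-methoxybenzoate | CCN(CC)C(=O)Oc1cc(C(=O)OC)c(OC)cc1CBr | intermediate
15 | lithium (3S,4S)-3-methyl-4-(2-methylbut-3-en-2-yl)-3-(prop-2-en-1-yl)cyclohex-1-en-1-olate | [Li]OC1=C[C@@](C)(CC=C)[C@H](C(C)(C)C=C)CC1 | intermediate
16 | methyl 5-[(diethylcarbamoyl)oxy]-2-methoxy-4-{[(1S,2S,3S)-2-methyl-3-(2-methylbut-3-en-2-yl)-6-oxo-2-(prop-2-en-1-yl)cyclohexyl]methyl}benzoate (C9 epimer of 17) | O=C1CC[C@@H](C(C)(C)C=C)[C@](C)(CC=C)[C@@H]1Cc1cc(OC)c(C(=O)OC)cc1OC(=O)N(CC)CC | intermediate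
17 | methyl 5-[(diethylcarbamoyl)oxy]-2-methoxy-4-{[(1R,2S,3S)-2-methyl-3-(2-methylbut-3-en-2-yl)-6-oxo-2-(prop-2-en-1-yl)cyclohexyl]methyl}benzoate | O=C1CC[C@@H](C(C)(C)C=C)[C@](C)(CC=C)[C@H]1Cc1cc(OC)c(C(=O)OC)cc1OC(=O)N(CC)CC | intermediate
18 | methyl 5-[(diethylcarbamoyl)oxy]-2-methoxy-4-{[(1R,4aS,8aS)-5,5,8a-trimethyl-2-oxo-1,2,3,4,4a,5,8,8a-octahydronaphthalen-1-yl]methyl}benzoate | O=C1CC[C@H]2C(C)(C)C=CC[C@]2(C)[C@H]1Cc1cc(OC)c(C(=O)OC)cc1OC(=O)N(CC)CC | intermediate
19 | methyl 5-[(diethylcarbamoyl)oxy]-2-methoxy-4-{[(1R,4aS,8aS)-5,5,8a-trimethyl-2-oxodecahydronaphthalen-1-yl]methyl}benzoate | O=C1CC[C@H]2C(C)(C)CCC[C@]2(C)[C@H]1Cc1cc(OC)c(C(=O)OC)cc1OC(=O)N(CC)CC | intermediate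
20 | methyl 5-[(diethylcarbamoyl)oxy]-2-methoxy-4-{[(1S,4aS,8aS)-5,5,8a-trimethyl-2-methylidenedecahydronaphthalen-1-yl]methyl}benzoate | C=C1CC[C@H]2C(C)(C)CCC[C@]2(C)[C@H]1Cc1cc(OC)c(C(=O)OC)cc1OC(=O)N(CC)CC | intermediate
21 | 5-(hydroxymethyl)-4-methoxy-2-{[(1S,4aS,8aS)-5,5,8a-trimethyl-2-methylidenedecahydronaphthalen-1-yl]methyl}phenol | C=C1CC[C@H]2C(C)(C)CCC[C@]2(C)[C@H]1Cc1cc(OC)c(CO)cc1O | intermediate
22 | 5-(hydroxymethyl)-4,4-dimethoxy-2-{[(1S,4aS,8aS)-5,5,8a-trimethyl-2-methylidenedecahydronaphthalen-1-yl]methyl}cyclohexa-2,5-dien-1-one | C=C1CC[C@H]2C(C)(C)CCC[C@]2(C)[C@H]1CC1=CC(OC)(OC)C(CO)=CC1=O | intermediate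
23 | (1R,6S)-4-(hydroxymethyl)-5,5-dimethoxy-1-{[(1S,4aS,8aS)-5,5,8a-trimethyl-2-methylidenedecahydronaphthalen-1-yl]methyl}-7-oxabicyclo[4.1.0]hept-3-en-2-one | C=C1CC[C@H]2C(C)(C)CCC[C@]2(C)[C@H]1C[C@@]12O[C@@H]1C(OC)(OC)C(CO)=CC2=O | intermediate
24 | (4R)-4-hydroxy-4-methyloxan-2-one, (R)-mevalonolactone | C[C@@]1(O)CCOC(=O)C1 | starting material
25 | potassium (3R)-3,5-dihydroxy-3-methylpentanoate | C[C@@](CC(=O)[O-])(O)CCO.[K+] | intermediate
26 | prop-2-en-1-yl (3R)-3,5-dihydroxy-3-methylpentanoate | C[C@@](CC(=O)OCC=C)(O)CCO | intermediate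
27 | (3R)-3-hydroxy-3-methyl-5-oxo-5-(prop-2-en-1-yloxy)pentanoic acid | C[C@@](CC(=O)OCC=C)(O)CC(=O)O | intermediate
28 | 1-(prop-2-en-1-yl) 5-({(1R,6S)-5,5-dimethoxy-2-oxo-1-{[(1S,4aS,8aS)-5,5,8a-trimethyl-2-methylidenedecahydronaphthalen-1-yl]methyl}-7-oxabicyclo[4.1.0]hept-3-en-4-yl}methyl) (3S)-3-hydroxy-3-methylpentanedioate | C=C1CC[C@H]2C(C)(C)CCC[C@]2(C)[C@H]1C[C@@]12O[C@@H]1C(OC)(OC)C(COC(=O)C[C@@](C)(O)CC(=O)OCC=C)=CC2=O | intermediate
29 | (3S)-5-({(1R,6S)-5,5-dimethoxy-2-oxo-1-{[(1S,4aS,8aS)-5,5,8a-trimethyl-2-methylidenedecahydronaphthalen-1-yl]methyl}-7-oxabicyclo[4.1.0]hept-3-en-4-yl}methoxy)-3-hydroxy-3-methyl-5-oxopentanoic acid | C=C1CC[C@H]2C(C)(C)CCC[C@]2(C)[C@H]1C[C@@]12O[C@@H]1C(OC)(OC)C(COC(=O)C[C@@](C)(O)CC(=O)O)=CC2=O | intermediate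
30 | 4'-oxomacrophorin D | C=C1CC[C@H]2C(C)(C)CCC[C@]2(C)[C@H]1C[C@@]12O[C@@H]1C(=O)C(COC(=O)C[C@@](C)(O)CC(=O)O)=CC2=O | target

Total step count: 22.
Longest linear sequence: 15 steps (steps 1–5, 11–17, 20–22).

Steps most likely to fail

1. Step 17. The peroxide may be delivered with poor facial selectivity, because the only stereocentres of the substrate are remote from the planar dienone, and some attack on the other alkene is conceivable. Fallback, setting out from 22: acid-catalysed exchange of the dimethyl ketal for (2R,4R)-pentane-2,4-diol (PPTS, benzene, 50 °C, removal of MeOH) would give the chiral spiroketal dienone F1, in which the axial methyl group of the dioxane shields one face next to C6'. Auxiliary-controlled Weitz–Scheffer epoxidation (H2O2, K2CO3, THF/H2O, 0 °C) would then give the epoxy spiroketal F2; the (2S,4S)-diol is taken instead if the (2R,4R)-ketal directs to the wrong face. Esterification with 27 as in step 20 would give the allyl ester F3, deallylation as in step 21 the acid F4, and hydrolysis of the dioxane ketal (48% aqueous HF, MeCN, 0 °C) comes back to the route at 30.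

2. Step 11. C-Alkylation at the neopentyl-type enolate carbon C9 may be slow, so that proton transfer, O-alkylation or attack on the ester of 14 compete, and the equilibration may leave some of the C9 epimer. Fallback, setting out from 8 and aldehyde 12: Mukaiyama aldol addition (BF3·OEt2, CH2Cl2, −78 °C) would give the β-hydroxy ketone F5, and dehydration (MsCl, Et3N, then DBU) the benzylidene ketone F6. Conjugate reduction with [(Ph3P)CuH]6 in benzene, with protonation of the enolate at C9 from the face anti to the C10 methyl group and the NaOMe equilibration of step 11, comes back to the route at 17.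

3. Step 5. The allyl nucleophile may add 1,2 to the carbonyl group, or fail to reach the congested β-carbon C10 next to the tert-alkyl-bearing C5. Fallback, setting out from 7: deliberate 1,2-addition (allylMgBr, CeCl3, THF, −78 °C) would give the tertiary bis-allylic alcohol F7, whose epimer with allyl trans to the C5 substituent is separated. Anionic oxy-Cope rearrangement (KH, 18-crown-6, THF, 0 °C) should transfer the allyl group suprafacially to C10 on the same ring face and produce the C8–C9 potassium enolate directly. Quenching with TMSCl/Et3N comes back to the route at 8.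

Further compounds
F1 | step 17 | (2R,4R)-11-(hydroxymethyl)-2,4-dimethyl-8-{[(1S,4aS,8aS)-5,5,8a-trimethyl-2-methylidenedecahydronaphthalen-1-yl]methyl}-1,5-dioxaspiro[5.5]undeca-7,10-dien-9-one | C=C1CC[C@H]2C(C)(C)CCC[C@]2(C)[C@H]1CC1=CC2(O[C@H](C)C[C@@H](C)O2)C(CO)=CC1=O
F2 | step 17 | 7,8-epoxide of F1, epoxide configured as in 23 | C=C1CC[C@H]2C(C)(C)CCC[C@]2(C)[C@H]1C[C@@]12O[C@@H]1C1(O[C@H](C)C[C@@H](C)O1)C(CO)=CC2=O
F3 | step 17 | mixed (3S)-3-hydroxy-3-methylpentanedioate of F2 (primary alcohol) and prop-2-en-1-ol | C=C1CC[C@H]2C(C)(C)CCC[C@]2(C)[C@H]1C[C@@]12O[C@@H]1C1(O[C@H](C)C[C@@H](C)O1)C(COC(=O)C[C@@](C)(O)CC(=O)OCC=C)=CC2=O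
F4 | step 17 | (3S)-3-hydroxy-3-methylpentanedioic acid monoester of F2 (free acid) | C=C1CC[C@H]2C(C)(C)CCC[C@]2(C)[C@H]1C[C@@]12O[C@@H]1C1(O[C@H](C)C[C@@H](C)O1)C(COC(=O)C[C@@](C)(O)CC(=O)O)=CC2=O
F5 | step 11 | methyl 5-[(diethylcarbamoyl)oxy]-4-{hydroxy[(2S,3S)-2-methyl-3-(2-methylbut-3-en-2-yl)-6-oxo-2-(prop-2-en-1-yl)cyclohexyl]methyl}-2-methoxybenzoate (mixture at C9 and C11) | O=C1CC[C@@H](C(C)(C)C=C)[C@](C)(CC=C)C1C(O)c1cc(OC)c(C(=O)OC)cc1OC(=O)N(CC)CC
F6 | step 11 | methyl 5-[(diethylcarbamoyl)oxy]-2-methoxy-4-{(E)-[(2S,3S)-2-methyl-3-(2-methylbut-3-en-2-yl)-6-oxo-2-(prop-2-en-1-yl)cyclohexylidene]methyl}benzoate (geometry immaterial) | O=C1CC[C@@H](C(C)(C)C=C)[C@](C)(CC=C)/C1=C\c1cc(OC)c(C(=O)OC)cc1OC(=O)N(CC)CC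
F7 | step 5 | (1R,4R)-3-methyl-4-(2-methylbut-3-en-2-yl)-1-(prop-2-en-1-yl)cyclohex-2-en-1-ol | O[C@]1(CC=C)C=C(C)[C@H](C(C)(C)C=C)CC1
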